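The two butenolide rings (O1–C2–C3–C4–C5) each join a fully substituted spiro C5, bearing O1, to an sp2 C4 that carries a heteroatom. This is a masked tetronic acid, so the route rests on cutting C3A–C4A and C3B–C4B. One base treatment of the finished cyclobutane (C5A–C6A–C6B–C5B, all four stereocentres in place) closes rings A and B together by twofold Dieckmann condensation and touches no stereocentre. The precursor is a dimethyl trans-3,4-dibromocyclobutane-1,2-dicarboxylate with a C2-symmetric core. Its trans tertiary oxygens carry one (S)- and one (R)-3-silyloxyhexanoyl group. The core is built from a 2-pyrone by 4π photocyclisation, bromination and β-lactone methanolysis.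

Key step: step 15

Remarks on the chemistry. Locants: butenolide O1–C2(=O)–C3–C4(Br)–C5 with C5 spiro; CHBr carbons C6; carbinol carbons C1'. Half A carries the (S)-side chain.
- Reading of the target: C5A and C5B are both S, C6A and C6B are both R, C1'A is S and C1'B is R. On the cyclobutane the two O1 are trans and the two Br are trans. Each Br is trans to O1 (cis to C4) on the neighbouring carbon.
- The core is C2-symmetric, so the two tertiary hydroxyls of the diol are homotopic and the order of attaching the two acids does not matter.
- An (S)/(R) pair of side chains is its own mirror image. The handedness of the molecule therefore rests on the core alone, and the core must be resolved no later than the monoester.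
- Design of the Dieckmann substrate: methyl esters are kept as the least hindered electrophiles at the neopentyl-type C4. The TBS ethers are kept as non-chelating, poor leaving groups. The substrate is assembled under acidic or neutral conditions only, because its parent diol is a double trans-bromohydrin.
- Assumption: racemic intermediates (from the photocyclisation to the diol) are drawn as the enantiomer that is carried on.

Step 1
Reactants: 1 methyl 3-oxohexanoate
Product: 2 methyl (3S)-3-hydroxyhexanoate
Conditions: H2 (50 atm), RuCl2[(S)-BINAP] (cat.), MeOH, 50 °C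
Reagents that add atoms: none
Why: Noyori asymmetric hydrogenation of a β-keto ester: chelation of ketone and ester oxygens to the (S)-BINAP–ruthenium hydride exposes one carbonyl face, which should set the (S)-carbinol centre that becomes C1' of half A.

Step 2
Reactants: 2 methyl (3S)-3-hydroxyhexanoate
Product: 3 methyl (3S)-3-(tert-butyldimethylsilyloxy)hexanoate
Conditions: TBSCl, imidazole, DMF, rt
Reagents that add atoms: tert-butyldimethylsilyl chloride, CC(C)(C)[Si](C)(C)Cl
Why: Imidazole-promoted silylation of a secondary alcohol touches no stereocentre and installs a bulky, non-chelating ether that is a poor leaving group from the later C3 enolate at low temperature.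

Step 3
Reactants: 3 methyl (3S)-3-(tert-butyldimethylsilyloxy)hexanoate
Product: 4 (3S)-3-(tert-butyldimethylsilyloxy)hexanoic acid
Conditions: LiOH, THF/MeOH/H2O, 0 °C to rt; then cold 1 M HCl to pH 3
Reagents that add atoms: lithium hydroxide, [Li+].[OH-]
Why: Saponification (acyl substitution by hydroxide) of an unhindered methyl ester is faster than β-elimination at or below room temperature, so the silyl ether and the carbinol centre should survive.

Step 4
Reactants: 1 methyl 3-oxohexanoate
Product: 5 methyl (3R)-3-hydroxyhexanoate
Conditions: H2 (50 atm), RuCl2[(R)-BINAP] (cat.), MeOH, 50 °C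
Reagents that add atoms: none
Why: The same Noyori hydrogenation with the enantiomeric ligand should deliver hydride to the opposite carbonyl face and set the (R)-carbinol centre that becomes C1' of half B.

Step 5
Reactants: 5 methyl (3R)-3-hydroxyhexanoate
Product: 6 methyl (3R)-3-(tert-butyldimethylsilyloxy)hexanoate
Conditions: TBSCl, imidazole, DMF, rt
Reagents that add atoms: tert-butyldimethylsilyl chloride, CC(C)(C)[Si](C)(C)Cl
Why: Imidazole-promoted silylation as in step 2, with no stereocentre touched.

Step 6
Reactants: 6 methyl (3R)-3-(tert-butyldimethylsilyloxy)hexanoate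
Product: 7 (3R)-3-(tert-butyldimethylsilyloxy)hexanoic acid
Conditions: LiOH, THF/MeOH/H2O, 0 °C to rt; then cold 1 M HCl to pH 3
Reagents that add atoms: lithium hydroxide, [Li+].[OH-]
Why: Saponification as in step 3, faster than β-elimination and without effect on the carbinol centre.

Step 7
Reactants: 8 galactaric acid (mucic acid)
Product: 9 3-acetoxy-2-oxo-2H-pyran-6-carboxylic acid
Conditions: Ac2O, pyridine, 100 °C; then cold aq HCl
Reagents that add atoms: acetic anhydride, CC(=O)OC(C)=O
Why: Acetylative dehydration of an aldaric acid, a known conversion of galactaric acid: peracetylation, δ-lactonisation and two β-eliminations of acetic acid lead to the conjugated 2-pyrone, and the four stereocentres are deliberately erased.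

Step 8
Reactants: 9 3-acetoxy-2-oxo-2H-pyran-6-carboxylic acid
Product: 10 methyl 3-hydroxy-2-oxo-2H-pyran-6-carboxylate
Conditions: MeOH, H2SO4 (cat.), reflux
Reagents that add atoms: methanol, CO
Why: Fischer esterification of the acid runs together with acid-catalysed transesterification of the enol acetate, and the 2-pyrone ring is known to tolerate hot acidic alcohols.

Step 9
Reactants: 10 methyl 3-hydroxy-2-oxo-2H-pyran-6-carboxylate
Product: 11 methyl 3-(tert-butyldimethylsilyloxy)-2-oxo-2H-pyran-6-carboxylate
Conditions: TBSCl, imidazole, CH2Cl2, 0 °C to rt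
Reagents that add atoms: tert-butyldimethylsilyl chloride, CC(C)(C)[Si](C)(C)Cl
Why: Silylation of the acidic enolic hydroxyl removes the hydrogen bond to C2=O that could drain the excited state by proton transfer and provides the bulky, non-participating oxygen substituent that step 11 relies on.

Step 10
Reactants: 11 methyl 3-(tert-butyldimethylsilyloxy)-2-oxo-2H-pyran-6-carboxylate
Product: 12 methyl (1R*,4R*)-4-(tert-butyldimethylsilyloxy)-3-oxo-2-oxabicyclo[2.2.0]hex-5-ene-1-carboxylate (racemic, kept in solution)
Conditions: hν (300 nm, Pyrex), degassed CH2Cl2 (0.01 M), −10 °C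
Reagents that add atoms: none
Why: Disrotatory 4π photochemical electrocyclisation of a 2-pyrone to its bicyclic β-lactone valence isomer, known for ester-substituted 2-pyrones; the obligatory cis ring fusion puts lactone O and lactone C=O on one face and CO2Me and OTBS on the other, which sets both quaternary centres and with them the trans relation of the two future C5–O1 bonds (racemic).

Step 11
Reactants: 12 methyl (1R*,4R*)-4-(tert-butyldimethylsilyloxy)-3-oxo-2-oxabicyclo[2.2.0]hex-5-ene-1-carboxylate
Product: 13 methyl (1R*,4R*,5R*,6R*)-5,6-dibromo-4-(tert-butyldimethylsilyloxy)-3-oxo-2-oxabicyclo[2.2.0]hexane-1-carboxylate (racemic; Br on C6 cis to CO2Me on C1, Br on C5 cis to the lactone C=O on C4)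
Conditions: Br2 (1.05 equiv), CH2Cl2, −20 °C to rt, dark
Reagents that add atoms: bromine, BrBr
Why: Electrophilic anti addition of bromine to a strained cyclobutene via a bromonium ion gives a trans-dibromide, and for steric and dipolar reasons bromide should enter syn to a carbon substituent (CO2Me or lactone C=O) and not syn to an oxygen substituent (bulky OTBS or lactone O), so that each bromine ends trans to the oxygen on the neighbouring carbon; brominating while the ring is still bicyclic also excludes conrotatory opening of the cyclobutene.

Step 12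
Reactants: 13 methyl (1R*,4R*,5R*,6R*)-5,6-dibromo-4-(tert-butyldimethylsilyloxy)-3-oxo-2-oxabicyclo[2.2.0]hexane-1-carboxylate
Product: 15 dimethyl (1R*,2R*,3R*,4R*)-3,4-dibromo-1,2-dihydroxycyclobutane-1,2-dicarboxylate (racemic), via monosilylated hydroxy diester 14 (not isolated)
Conditions: 1.25 M HCl in MeOH, 0 °C to rt; evaporate; then 48% aq HF, MeCN, rt
Reagents that add atoms: methanol, CO
Why: Acid-catalysed acyl–oxygen methanolysis of the strained β-lactone and fluoride-driven desilylation touch no stereocentre, and acidic media are chosen because a tertiary alkoxide trans to a neighbouring bromine could close to an epoxide or fragment the four-membered ring.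

Step 13
Reactants: 15 dimethyl (1R*,2R*,3R*,4R*)-3,4-dibromo-1,2-dihydroxycyclobutane-1,2-dicarboxylate; 4 (3S)-3-(tert-butyldimethylsilyloxy)hexanoic acid
Product: 16 dimethyl (1R,2R,3R,4R)-3,4-dibromo-1-{[(3S)-3-(tert-butyldimethylsilyloxy)hexanoyl]oxy}-2-hydroxycyclobutane-1,2-dicarboxylate (single diastereomer)
Conditions: 4 (1 equiv), DCC, DMAP, CH2Cl2, 0 °C to rt; separation of the two diastereomeric monoesters on silica gel
Reagents that add atoms: none
Why: Steglich esterification of one of two homotopic tertiary hydroxyls, the second being slowed by the added bulk, converts the enantiomers of the core into diastereomeric monoesters, so the building block doubles as resolving agent and chromatographic separation should make the four ring stereocentres absolute (to be assigned by X-ray diffraction using the anomalous scattering of bromine).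

Step 14
Reactants: 16 (1R,2R,3R,4R)-monoester; 7 (3R)-3-(tert-butyldimethylsilyloxy)hexanoic acid
Product: 17 dimethyl (1R,2R,3R,4R)-3,4-dibromo-1-{[(3S)-3-(tert-butyldimethylsilyloxy)hexanoyl]oxy}-2-{[(3R)-3-(tert-butyldimethylsilyloxy)hexanoyl]oxy}cyclobutane-1,2-dicarboxylate
Conditions: 7 (3 equiv), DCC, DMAP (stoichiometric), CH2Cl2, rt to 40 °C
Reagents that add atoms: none
Why: Second Steglich esterification, driven by excess activated acid and stoichiometric DMAP; only one hydroxyl is left, so the (S)/(R) pair of side chains is placed without any regiochemical question and no stereocentre is touched.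

Step 15
Reactants: 17 dimethyl (1R,2R,3R,4R)-3,4-dibromo-1,2-bis(3-silyloxyhexanoyloxy)cyclobutane-1,2-dicarboxylate, (3S) and (3R) side chains
Product: 18 (5S,6S,11R,12R)-11,12-dibromo-4,10-dihydroxy-3-[(1S)-1-(tert-butyldimethylsilyloxy)butyl]-9-[(1R)-1-(tert-butyldimethylsilyloxy)butyl]-1,7-dioxadispiro[4.0.4.2]dodeca-3,9-diene-2,8-dione (dispiro bis(tetronic acid))
Conditions: LiN(SiMe3)2 (5 equiv), THF, −78 °C, slow addition of 17 to the base, then to −40 °C; cold 1 M HCl to pH 3; used without chromatography
Reagents that add atoms: none
Why: LiN(SiMe3)2 removes one C3–H from each acyloxy group, each ester enolate adds to the methyl ester carbonyl C4 that sits on the same C5, methoxide leaves, and further base converts each β-keto lactone into its tetronate, which makes both closures irreversible and forms C3A–C4A and C3B–C4B in one operation. The closest known reaction is the Dieckmann (intramolecular Claisen) condensation of α-acyloxy esters to tetronic acids, which runs with lithium amides at −78 °C and is applied here twice in one molecule. Rings A and B each close in the 5-(enolendo)-exo-trig mode, a formally awkward geometry that is nevertheless the regular course for this substrate class because the ring oxygen O1 lets the enolate twist into overlap with C4=O. No stereocentre is formed and none should be lost, since C5A and C5B carry no hydrogen, C1' and C6 are not deprotonated under these conditions, and the tetrahedral intermediates at C4 are cis, not anti, to the neighbouring C6–Br bond and so cannot fragment. The step needs site selectivity for the geminal ester (five-membered spiro ring) over the cis-vicinal ester on the other C5 (six-membered fused ring), and chemoselectivity for acylation over loss of silyloxide from C1', over C- or O-alkylation at C6 (geometrically open because O1 is trans to the neighbouring bromine) and over attack at bromine. These are secured by the geminal placement of O1 and C4 on a quaternary C5, which holds enolate and ester in contact (acylated malates likewise give only tetronic acids), by the fact that alkylation would be a 5-(enolendo)-exo-tet process at a neopentyl-type cyclobutyl carbon, and by low temperature, inverse addition and the non-chelating TBS ether, which keep elimination slow.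

Step 16
Reactants: 18 dispiro bis(tetronic acid)
Product: 19 (5S,6S,11R,12R)-4,10,11,12-tetrabromo-3-[(1S)-1-(tert-butyldimethylsilyloxy)butyl]-9-[(1R)-1-(tert-butyldimethylsilyloxy)butyl]-1,7-dioxadispiro[4.0.4.2]dodeca-3,9-diene-2,8-dione
Conditions: (COBr)2, DMF, 2,6-di-tert-butyl-4-methylpyridine, CH2Cl2, 0 °C to rt
Reagents that add atoms: oxalyl bromide, O=C(Br)C(Br)=O
Why: Vilsmeier-type halogenation of a vinylogous acid, a known route to 4-bromobutenolides: the tetronic acid oxygen is activated by the bromoiminium salt made from oxalyl bromide and DMF, bromide then substitutes at C4 by addition–elimination, and the hindered pyridine takes up HBr to protect the silyl ethers.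

Step 17
Reactants: 19 tetrabromide bis(silyl ether)
Product: 20 (5S,6S,11R,12R)-4,10,11,12-tetrabromo-3-[(1S)-1-hydroxybutyl]-9-[(1R)-1-hydroxybutyl]-1,7-dioxadispiro[4.0.4.2]dodeca-3,9-diene-2,8-dione
Conditions: HF·pyridine, THF, 0 °C to rt (polyethylene flask)
Reagents that add atoms: none
Why: Fluoride-driven cleavage of secondary TBS ethers in a mildly acidic medium avoids basic fluoride sources that could attack the β-bromobutenolides or the alkyl bromides, and the C1'–O bonds are not broken, so configuration is retained.

Step 18
Reactants: 20 tetrabromo diol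
Product: 21 (1S)-1-{(5S,6S,11R,12R)-9-[(1R)-1-acetoxybutyl]-4,10,11,12-tetrabromo-2,8-dioxo-1,7-dioxadispiro[4.0.4.2]dodeca-3,9-dien-3-yl}butyl acetate (CNP0266230.1)
Conditions: Ac2O, Sc(OTf)3 (cat.), MeCN, 0 °C
Reagents that add atoms: acetic anhydride, CC(=O)OC(C)=O
Why: Lewis acid-catalysed acetylation with acetic anhydride takes place at oxygen with retention at C1' and avoids nucleophilic amine catalysts that could substitute the C4 bromides by addition–elimination.

Compound list
1 | methyl 3-oxohexanoate | CCCC(=O)CC(=O)OC | starting material
2 | methyl (3S)-3-hydroxyhexanoate | CCC[C@H](O)CC(=O)OC | intermediate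
3 | methyl (3S)-3-(tert-butyldimethylsilyloxy)hexanoate | CCC[C@H](O[Si](C)(C)C(C)(C)C)CC(=O)OC | intermediate
4 | (3S)-3-(tert-butyldimethylsilyloxy)hexanoic acid | CCC[C@H](O[Si](C)(C)C(C)(C)C)CC(=O)O | intermediate
5 | methyl (3R)-3-hydroxyhexanoate | CCC[C@@H](O)CC(=O)OC | intermediate
6 | methyl (3R)-3-(tert-butyldimethylsilyloxy)hexanoate | CCC[C@@H](O[Si](C)(C)C(C)(C)C)CC(=O)OC | intermediate
7 | (3R)-3-(tert-butyldimethylsilyloxy)hexanoic acid | CCC[C@@H](O[Si](C)(C)C(C)(C)C)CC(=O)O | intermediate
8 | galactaric acid (meso) | OC(=O)[C@H](O)[C@@H](O)[C@@H](O)[C@H](O)C(=O)O | starting material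
9 | 3-acetoxy-2-oxo-2H-pyran-6-carboxylic acid | CC(=O)OC1=CC=C(C(=O)O)OC1=O | intermediate
10 | methyl 3-hydroxy-2-oxo-2H-pyran-6-carboxylate | COC(=O)C1=CC=C(O)C(=O)O1 | intermediate
11 | methyl 3-(tert-butyldimethylsilyloxy)-2-oxo-2H-pyran-6-carboxylate | COC(=O)C1=CC=C(O[Si](C)(C)C(C)(C)C)C(=O)O1 | intermediate
12 | methyl (1R*,4R*)-4-(tert-butyldimethylsilyloxy)-3-oxo-2-oxabicyclo[2.2.0]hex-5-ene-1-carboxylate, racemic | COC(=O)[C@]12OC(=O)[C@@]1(O[Si](C)(C)C(C)(C)C)C=C2 | intermediate
13 | methyl (1R*,4R*,5R*,6R*)-5,6-dibromo-4-(tert-butyldimethylsilyloxy)-3-oxo-2-oxabicyclo[2.2.0]hexane-1-carboxylate, racemic | COC(=O)[C@]12OC(=O)[C@@]1(O[Si](C)(C)C(C)(C)C)[C@@H](Br)[C@@H]2Br | intermediate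
14 | dimethyl (1R*,2R*,3R*,4R*)-3,4-dibromo-1-hydroxy-2-(tert-butyldimethylsilyloxy)cyclobutane-1,2-dicarboxylate, racemic, not isolated | O[C@]1(C(=O)OC)[C@@H](Br)[C@H](Br)[C@@]1(C(=O)OC)O[Si](C)(C)C(C)(C)C | intermediate
15 | dimethyl (1R*,2R*,3R*,4R*)-3,4-dibromo-1,2-dihydroxycyclobutane-1,2-dicarboxylate, racemic | O[C@]1(C(=O)OC)[C@@H](Br)[C@H](Br)[C@@]1(C(=O)OC)O | intermediate
16 | dimethyl (1R,2R,3R,4R)-3,4-dibromo-1-{[(3S)-3-(tert-butyldimethylsilyloxy)hexanoyl]oxy}-2-hydroxycyclobutane-1,2-dicarboxylate | CCC[C@H](O[Si](C)(C)C(C)(C)C)CC(=O)O[C@]1(C(=O)OC)[C@@H](Br)[C@H](Br)[C@@]1(C(=O)OC)O | intermediate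
17 | dimethyl (1R,2R,3R,4R)-3,4-dibromo-1-{[(3S)-3-(tert-butyldimethylsilyloxy)hexanoyl]oxy}-2-{[(3R)-3-(tert-butyldimethylsilyloxy)hexanoyl]oxy}cyclobutane-1,2-dicarboxylate | CCC[C@H](O[Si](C)(C)C(C)(C)C)CC(=O)O[C@]1(C(=O)OC)[C@@H](Br)[C@H](Br)[C@@]1(C(=O)OC)OC(=O)C[C@@H](CCC)O[Si](C)(C)C(C)(C)C | intermediate
18 | dispiro bis(tetronic acid) trans-dibromide, (5S,6S,11R,12R), (1S)-silyloxybutyl on ring A and (1R)-silyloxybutyl on ring B | CCC[C@H](O[Si](C)(C)C(C)(C)C)C1=C(O)[C@@]2(OC1=O)[C@@H](Br)[C@H](Br)[C@@]21OC(=O)C([C@@H](CCC)O[Si](C)(C)C(C)(C)C)=C1O | intermediate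
19 | dispiro bis(4-bromobutenolide) bis(TBS ether), (5S,6S,11R,12R), side chains (1S) and (1R) | CCC[C@H](O[Si](C)(C)C(C)(C)C)C1=C(Br)[C@@]2(OC1=O)[C@@H](Br)[C@H](Br)[C@@]21OC(=O)C([C@@H](CCC)O[Si](C)(C)C(C)(C)C)=C1Br | intermediate
20 | dispiro bis(4-bromobutenolide) diol, (5S,6S,11R,12R), side chains (1S) and (1R) | CCC[C@H](O)C1=C(Br)[C@@]2(OC1=O)[C@@H](Br)[C@H](Br)[C@@]21OC(=O)C([C@@H](CCC)O)=C1Br | intermediate
21 | CNP0266230.1, dispiro bis(4-bromobutenolide) diacetate, (5S,6S,11R,12R), side chains (1S) and (1R) | CCC[C@H](OC(C)=O)C1=C(Br)[C@@]2(OC1=O)[C@@H](Br)[C@H](Br)[C@@]21OC(=O)C([C@@H](CCC)OC(C)=O)=C1Br | target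

Total step count: 18.
Longest linear sequence: 12 steps (8 to 21, steps 7–18).

Steps most likely to fail

1. Step 15.
- What may go wrong: the C3 enolates may lose silyloxide from C1' by β-elimination before they acylate. Enolate attack at bromine (debromination of the vicinal dibromide) is a second drain.
- Fallback: the leaving group is taken out of the nucleophile, and the C1' oxygen is brought in after ring closure. The fallback sets out from diol 15.
- Hexanoic anhydride and DMAP give dimethyl (1R,2R,3R,4R)-3,4-dibromo-1,2-bis(hexanoyloxy)cyclobutane-1,2-dicarboxylate F1, which is resolved by HPLC on a chiral stationary phase.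
- LiN(SiMe3)2 at −78 °C closes it to the dispiro bis(3-butyltetronic acid) F2.
- Oxalyl bromide and DMF give the dispiro bis(4-bromo-3-butylbutenolide) F3.
- Wohl–Ziegler bromination (NBS, dibenzoyl peroxide, PhCF3, reflux) at the two allylic C1' positions gives the bis(1-bromobutyl) hexabromide F4.
- AgOAc in AcOH replaces both C1' bromides by acetate, and the fallback comes back to the route at target 21.
- The price: C1' is no longer controlled. The (S,R), (S,S) and (R,R) isomers are diastereomers. The wanted unlike isomer has twice the statistical weight of either like isomer and has to be separated by HPLC.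

2. Step 11.
- What may go wrong: poor site selectivity in the opening of the bromonium ion would divert material to the trans-dibromide with both bromines cis to the neighbouring oxygen.
- Fallback: separation and recycling replace reliance on kinetic selectivity. Setting out from alkene 12, the bromination mixture is separated by chromatography or crystallisation.
- The unwanted (1R*,4R*,5S*,6S*)-dibromo β-lactone F5 is debrominated with zinc dust in THF containing a little AcOH at 0 °C (reductive elimination of a vicinal dibromide).
- This comes back to the route at 12, and the alkene is brominated again.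

3. Step 10.
- What may go wrong: the donor–acceptor pyrone may close inefficiently in the excited state, through radiationless decay, reversible opening to the ketene or photodimerisation.
- Fallback: the chromophore is changed, not the lamp. Setting out from acid 9, trimethylsilyldiazomethane gives methyl 3-acetoxy-2-oxo-2H-pyran-6-carboxylate F6. Its weaker donor brings it closer to the ester-substituted pyrones for which the closure is established.
- Irradiation gives the 4-acetoxy bicyclic β-lactone F7.
- Bromine gives the 4-acetoxy dibromo β-lactone F8. Participation of the acetate in the opening of the bromonium ion then has to be watched.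
- HCl in MeOH opens the lactone and removes the acetate in one operation. This comes back to the route at diol 15 and saves the silylation and the HF treatment.

Further compounds
F1 | step 15 | dimethyl (1R,2R,3R,4R)-3,4-dibromo-1,2-bis(hexanoyloxy)cyclobutane-1,2-dicarboxylate | CCCCCC(=O)O[C@]1(C(=O)OC)[C@@H](Br)[C@H](Br)[C@@]1(C(=O)OC)OC(=O)CCCCC
F2 | step 15 | dispiro bis(3-butyltetronic acid) trans-dibromide | CCCCC1=C(O)[C@@]2(OC1=O)[C@@H](Br)[C@H](Br)[C@@]21OC(=O)C(CCCC)=C1O
F3 | step 15 | dispiro bis(4-bromo-3-butylbutenolide) trans-dibromide | CCCCC1=C(Br)[C@@]2(OC1=O)[C@@H](Br)[C@H](Br)[C@@]21OC(=O)C(CCCC)=C1Br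
F4 | step 15 | bis(1-bromobutyl) hexabromide, mixture at both C1' | CCCC(Br)C1=C(Br)[C@@]2(OC1=O)[C@@H](Br)[C@H](Br)[C@@]21OC(=O)C(C(Br)CCC)=C1Br
F5 | step 11 | methyl (1R*,4R*,5S*,6S*)-5,6-dibromo-4-(tert-butyldimethylsilyloxy)-3-oxo-2-oxabicyclo[2.2.0]hexane-1-carboxylate, racemic | COC(=O)[C@]12OC(=O)[C@@]1(O[Si](C)(C)C(C)(C)C)[C@H](Br)[C@H]2Br
F6 | step 10 | methyl 3-acetoxy-2-oxo-2H-pyran-6-carboxylate | COC(=O)C1=CC=C(OC(C)=O)C(=O)O1
F7 | step 10 | methyl (1R*,4R*)-4-acetoxy-3-oxo-2-oxabicyclo[2.2.0]hex-5-ene-1-carboxylate, racemic | COC(=O)[C@]12OC(=O)[C@@]1(OC(C)=O)C=C2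
F8 | step 10 | methyl (1R*,4R*,5R*,6R*)-4-acetoxy-5,6-dibromo-3-oxo-2-oxabicyclo[2.2.0]hexane-1-carboxylate, racemic | COC(=O)[C@]12OC(=O)[C@@]1(OC(C)=O)[C@@H](Br)[C@@H]2Br
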